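**Conventions and definitions**

- Atom labels used throughout: C1 is the methyl-bearing alkene carbon, C2 the alkene CH, C3 the ring CH2, C4 the CH–O carbon, C5 the CMe2 carbon, C6 the ring CH, and C7 the exocyclic carbon on C6 (carboxyl carbon early, OCH2 carbon late).
- Amine 5 is defined as the enantiomer of 1-phenylethylamine that gives the less soluble diastereomeric salt with the (S)-acid. A test crystallisation shows which one this is.
- Remark: commercial ethyl safranate may contain double-bond isomers. They are carried through step 1 together, because step 2 brings them to the same dianion.

## Analysis of the target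

Target 16 is a monocyclic terpenoid. Its cyclohexene ring carries a trisubstituted C1=C2 alkene, a quaternary C5 with two methyl groups, an isovalerate on C4 and, on C6, a CH2 group (C7) bound through oxygen to position 7 of a coumarin. There are two stereocentres, C4 (R) and C6 (S), on either side of the quaternary carbon, and the C4–O and C6–C7 bonds lie on the same face of the ring (cis-1,3). The coumarin lactone and the isovalerate do not tolerate hydride, hydroxide or alkoxide. The alkene is β,γ to C7, so whenever C7 is a carbonyl the C6–H bond is acidic and the double bond can slip to C6=C1, which erases C6. A free hydroxyl on C4 and an activated C7 are also placed to close a five-membered cyclic ether. The synthesis is hard because the two stereocentres communicate only across C5, and because C6 is a tertiary allylic carbon without a heteroatom, a poor site for direct asymmetric construction. The plan rests on the cis-1,3 relation: the oxygen on C4 and C7 on C6 can be the two ends of one γ-lactone spanning C4 and C6 over C5 (a 6-oxabicyclo[3.2.1]octane). Such a bridge can only form cis, so a C7 carboxyl group can deliver the C4 oxygen and C6 then dictates C4.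

## Retrosynthetic reasoning

**Aryl ether (C7–O).** The bond between C7 and the coumarin oxygen is cut first, giving the primary alcohol 14 and umbelliferone 15. Making this bond last keeps the coumarin away from every hydride and base in the route. The forward reaction is a redox condensation at a primary carbon, which touches no stereocentre. The C4 oxygen must already be acylated at this point: a free C4 hydroxyl would attack the activated C7 and close a bridged bicyclic ether.

**Ester and temporary silyl group (C4–O acyl, C7–O silyl).** Alcohol 14 comes from silyl ether 13 by cleavage of the Si–O bond, and 13 from alcohol 11 and isovaleryl chloride 12. Compound 11 is the mono-silyl ether of diol 10. The two hydroxyls of 10 are told apart by their surroundings: primary at C7, secondary and next to the quaternary C5 at C4. The two extra steps are the price for never having a free C4 hydroxyl beside an activated C7.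

**Diol from lactone (C7 oxidation level; C3–H).** Both C–O bonds of 10 are contained in the bridged lactone 9, so 10 is traced to 9 by raising C7 to the carboxyl level. Lactone 9 is traced to iodolactone 8 by exchanging the C3 hydrogen for a halogen. In 9 and 8, C6 is a bridgehead: it cannot enolise, so the alkene stays at C1=C2 and C6 keeps its configuration while C7 is a carbonyl.

**Key disconnection (C4–O, lactone ring).** Cutting the C4–O bond of 8 and removing the halogen from C3 opens the bicycle to the diene acid 7. This is the place to cut because it removes the C4 stereocentre altogether: only C6 remains to be controlled. The forward reaction has to add the carboxyl oxygen to C4 of the C3=C4 alkene and an electrophilic halogen to the diene, and it can only do so cis to C7.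

**Single enantiomer of the acid (resolution).** Acid 7 is set free from its crystalline ammonium salt 6, which is formed from the racemic acid 4 and amine 5. The C6 centre is selected, not made, and the unwanted enantiomer can be recycled because the dianion 3 is achiral.

**Diene out of conjugation (C6–H).** Racemic 4 comes from the conjugated acid 2 through dianion 3, by removing a proton at C4 and returning one at C6. Acid 2 is the saponification product of the commercial ester 1.

## Alternatives that were turned down

**Alternative 1:** Ring-closing metathesis.
- Disconnection: the C1=C2 double bond of the ring.
- Forward key step: the acyclic diol A2, (2S,4R)-3,3-dimethyl-2-(prop-1-en-2-yl)hept-6-ene-1,4-diol, has an isopropenyl group on C6 and an allyl group on C4. The second-generation Grubbs catalyst (H2IMes)(PCy3)Cl2Ru=CHPh would close it to the cyclohexene diol A1, which is the same compound as 10.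
- For: the alkene position is written by the bond that is formed. There is no extended enolate, no allyl radical and no allylic halide, and closing a 1,1-disubstituted and a monosubstituted alkene to a six-membered trisubstituted alkene is among the most dependable metatheses. On alkene regiocontrol this plan is stronger than the chosen one.
- Against: A2 must carry both stereocentres before the ring exists. They sit on either side of the quaternary C5, so each needs its own asymmetric operation on a crowded acyclic chain. The isopropenyl-bearing C6 is still allylic and, at some stage, α to a carbonyl, so the conjugation problem is only moved into the chain. The steps needed to reach A2 would exceed steps 1 to 7 of the chosen route.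
- Comparison: the chosen strategy gives up the clean alkene placement, but it starts from a ring that can be bought and lets C6 fix C4 through the lactone bridge.

**Alternative 2:** Vinylketene cycloaddition, then oxygen insertion.
- Disconnection: C5–C6 and C4–C7 together, through the cyclobutanone chrysanthenone A3; then insertion of oxygen into the C4–C7 bond (Baeyer–Villiger).
- Forward key step: geranoyl chloride A4 loses HCl with a tertiary amine to give the vinylketene A5, (3Z)-3,7-dimethylocta-1,3,6-trien-1-one. Its ketene C=C adds across the remote trisubstituted alkene and closes the cyclohexene and the four-membered ketone of A3. A peroxide would then have to insert oxygen between C7 and C4 to reach the racemate of 9.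
- For: it is by far the shortest way to the skeleton, two operations from a cheap acyclic acid chloride. The four-membered bridge enforces the same cis relation of C4 and C6 as the lactone, and the alkene is born at C1=C2. On step economy it is stronger than the chosen route.
- Against: A3 would form as a racemate, and a thermal ketene cycloaddition offers no handle for asymmetric induction, so a resolution would come late and without recycling. The oxygen insertion must choose between two bridgehead carbons: C6 is allylic as well as secondary and should migrate at least as readily as C4, which would put the ring oxygen on C6 and give the wrong constitution. The trisubstituted alkene also competes for an electrophilic peroxide.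
- Comparison: in the chosen route C7 is bonded to C6 from the start, so the migratory-aptitude question does not arise, and the configuration is fixed at the acid stage, where the wrong enantiomer is recycled through 3.

**Alternative 3:** Samarium Reformatsky closure of a bridged lactone.
- Disconnection: the C6–C1 bond, with the β-hydroxy lactone A6 as retron.
- Forward key step: the α-bromo lactone A7, (5R)-3-bromo-4,4-dimethyl-5-(3-oxobutyl)oxolan-2-one, is reduced by SmI2 to a samarium enolate. Its α-carbon C6 adds to the ketone carbon C1 and closes the carbocycle, giving A6, (1R,5R)-2-hydroxy-2,8,8-trimethyl-6-oxabicyclo[3.2.1]octan-7-one, as carbinol epimers. Dehydration of A6 would lead to 9.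
- For: C6 is a bridgehead from the moment the ring closes, so conjugation never threatens. C4 can be set in the acyclic precursor of A7 by a dependable asymmetric reduction or allylation, so no resolution is needed; in this respect it is stronger than the chosen route. The side chain on C4 can reach only one face of the enolate, so the cis relation is enforced.
- Against: A7 has to be assembled (lactone with the quaternary carbon, ketone side chain, bromide), which costs more steps than reaching 7. The aldolate of A6 is a strained β-hydroxy lactone that can revert by retro-aldol cleavage. The dehydration must take a hydrogen from C2 and not from the methyl group, a regiochemical question of the same kind as the hydrogen transfer in step 6, at the cost of an extra step.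
- Comparison: the chosen route reaches 9 from 7 in two steps without forming a C–C bond.

Key step: step 5

## Route

Step 1
Reactants: 1 ethyl safranate (ethyl 2,6,6-trimethylcyclohexa-1,3-diene-1-carboxylate)
Product: 2 safranic acid (2,6,6-trimethylcyclohexa-1,3-diene-1-carboxylic acid)
Conditions: KOH, EtOH–H2O, reflux; then 2 M HCl, 0 °C
Reagents that add atoms: potassium hydroxide, [K+].[OH-]
Why: Saponification of a hindered conjugated ester under forcing conditions; any double-bond isomerisation of the ester on the way is harmless because step 2 converges the isomers, and the carboxylate formed is inert to further base.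

Step 2
Reactants: 2 safranic acid
Product: 4 rac-2,6,6-trimethylcyclohexa-2,4-diene-1-carboxylic acid (racemic α-safranic acid), via dilithium trienediolate 3 (not isolated)
Conditions: LiN(i-Pr)2 (1.95 equiv), THF, −78 → 20 °C; then −78 °C, inverse quench into AcOH–THF; cold 1 M HCl
Reagents that add atoms: none
Why: Deconjugation of an unsaturated carboxylic acid through its dianion with kinetic α-protonation. The slight deficit of base leaves some carboxylate as a proton shuttle, so that on warming the dianions should settle on the fully conjugated 3 (proton lost from C4) and not on the cross-conjugated isomer from the C1 methyl group; protonation at low temperature should then occur at C6, the carbon α to the carboxylate, and gives the racemate.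

Step 3
Reactants: 4 racemic α-safranic acid; 5 1-phenylethylamine (the enantiomer found to crystallise the (S)-acid)
Product: 6 1-phenylethanaminium (1S)-2,6,6-trimethylcyclohexa-2,4-diene-1-carboxylate (crystalline salt, collected by filtration)
Conditions: 5 (0.55 equiv), 2-propanol, 60 → 5 °C; recrystallise to constant rotation
Reagents that add atoms: none
Why: Classical resolution through diastereomeric ammonium carboxylates by the half-equivalent method; no stereocentre is formed, C6 is selected, and the acid left in the mother liquor goes back to step 2, where 3 erases its configuration.

Step 4
Reactants: 6 ammonium salt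
Product: 7 (1S)-2,6,6-trimethylcyclohexa-2,4-diene-1-carboxylic acid ((S)-α-safranic acid)
Conditions: 1 M HCl, Et2O, 0 °C
Reagents that add atoms: none
Why: Protonation of the carboxylate and extraction; cold dilute acid and short contact avoid acid-promoted migration of the diene, and C6 is not enolisable under these conditions.

Step 5
Reactants: 7 (S)-α-safranic acid
Product: 8 (1S,4S,5S)-4-iodo-2,8,8-trimethyl-6-oxabicyclo[3.2.1]oct-2-en-7-one (iodine trans to the lactone oxygen)
Conditions: I2 (1.5 equiv), NaHCO3 (3 equiv), CH2Cl2–H2O, 0 °C, dark; then aq. Na2S2O3; crude product used at once
Reagents that add atoms: iodine, II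
Why: Iodolactonisation of a γ,δ-unsaturated acid, the reaction by which cyclohex-3-ene-1-carboxylic acids give 4-iodo-6-oxabicyclo[3.2.1]octan-7-ones. Iodine complexes the diene reversibly; with the carboxylate pseudoaxial on C6, one of its oxygens opens the C3=C4 iodonium ion at C4 from the face opposite to iodine and forms the C4–O bond. The γ-lactone ring (O, C7, C6, C5, C4) closes in the 5-exo mode and completes the bridged bicycle. C4 is set by geometry, since a bridge over C5 can only span cis positions, so the C6 centre of 7 dictates it; C3 is set by anti addition and is removed in step 6. The selectivity needed is one of site: oxygen must bond to C4 and not to C1 (four-membered lactone), C2 (5-endo closure across C1=C2) or C3 (six-membered lactone through a boat); the five-membered exo closure should be the fastest of these under NaHCO3 at 0 °C, and reversible complexation lets the substrate drain through it. If iodine instead ends on C1 with oxygen on C4 (conjugate addition), the tertiary allylic iodide leads to 9 through the same allyl radical. Once the bridge is closed, C6 is a bridgehead and can neither epimerise nor let the alkene move into conjugation.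

Step 6
Reactants: 8 iodolactone
Product: 9 (1S,5R)-2,8,8-trimethyl-6-oxabicyclo[3.2.1]oct-2-en-7-one
Conditions: Bu3SnH (1.2 equiv), Et3B (cat.), air, toluene, 0 °C
Reagents that add atoms: none
Why: Radical chain dehalogenation; the allyl radical over C1–C2–C3 should take hydrogen from Bu3SnH at the less hindered secondary terminus C3, which returns the trisubstituted C1=C2 alkene, and the C4–O bond β to a stabilised allyl radical should not fragment. C4 and C6 are untouched.

Step 7
Reactants: 9 bridged lactone
Product: 10 (1R,5S)-5-(hydroxymethyl)-4,6,6-trimethylcyclohex-3-en-1-ol (cis diol)
Conditions: LiAlH4, THF, 0 °C → rt; H2O, aq. NaOH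
Reagents that add atoms: none
Why: Reduction of a lactone to a diol with LiAlH4; both C–O bonds at the stereocentres stay intact, and C7 leaves the carbonyl level without C6 having been enolisable at any point.

Step 8
Reactants: 10 diol
Product: 11 (1R,5S)-5-[(tert-butyldimethylsilyl)oxymethyl]-4,6,6-trimethylcyclohex-3-en-1-ol
Conditions: TBSCl (1.05 equiv), imidazole, CH2Cl2, 0 °C
Reagents that add atoms: tert-butyldimethylsilyl chloride, CC(C)(C)[Si](C)(C)Cl
Why: Selective silylation of a primary alcohol in the presence of a secondary one that sits next to the quaternary C5.

Step 9
Reactants: 11 silyl ether; 12 isovaleryl chloride (3-methylbutanoyl chloride)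
Product: 13 (1R,5S)-5-[(tert-butyldimethylsilyl)oxymethyl]-4,6,6-trimethylcyclohex-3-en-1-yl 3-methylbutanoate
Conditions: pyridine, DMAP (cat.), CH2Cl2, 0 °C → rt
Reagents that add atoms: none
Why: DMAP-catalysed acylation of a hindered secondary alcohol with an acid chloride; the C4–O bond is not broken, so the configuration is kept.

Step 10
Reactants: 13 silyl ether ester
Product: 14 (1R,5S)-5-(hydroxymethyl)-4,6,6-trimethylcyclohex-3-en-1-yl 3-methylbutanoate
Conditions: HF·pyridine, pyridine–THF, 0 °C → rt
Reagents that add atoms: none
Why: Fluoride cleavage of a primary silyl ether under buffered, non-basic conditions, chosen so that the isovalerate does not migrate from the C4 oxygen to the C7 oxygen and the alkene is not isomerised.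

Step 11
Reactants: 14 primary alcohol; 15 umbelliferone (7-hydroxy-2H-chromen-2-one)
Product: 16 (1R,5S)-4,6,6-trimethyl-5-[(2-oxo-2H-chromen-7-yl)oxymethyl]cyclohex-3-en-1-yl 3-methylbutanoate (target)
Conditions: PPh3, DIAD, THF, 0 °C → rt
Reagents that add atoms: none
Why: Mitsunobu etherification of a primary alcohol with an acidic phenol; substitution takes place at C7, which is not a stereocentre, and with the C4 oxygen already acylated there is no internal nucleophile to close the bridged ether.

## Compound list

1 | ethyl safranate (ethyl 2,6,6-trimethylcyclohexa-1,3-diene-1-carboxylate) | CCOC(=O)C1=C(C)C=CCC1(C)C | starting material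
2 | safranic acid (2,6,6-trimethylcyclohexa-1,3-diene-1-carboxylic acid) | OC(=O)C1=C(C)C=CCC1(C)C | intermediate
3 | dilithium (2,6,6-trimethylcyclohexa-2,4-dien-1-ylidene)methanediolate | [Li+].[Li+].[O-]C([O-])=C1C(C)=CC=CC1(C)C | intermediate (not isolated)
4 | rac-2,6,6-trimethylcyclohexa-2,4-diene-1-carboxylic acid (racemic α-safranic acid) | CC1=CC=CC(C)(C)C1C(O)=O | intermediate
5 | 1-phenylethylamine (one enantiomer; the SMILES of 5 and 6 omit its configuration) | CC(N)c1ccccc1 | starting material
6 | 1-phenylethanaminium (1S)-2,6,6-trimethylcyclohexa-2,4-diene-1-carboxylate | CC([NH3+])c1ccccc1.CC1=CC=CC(C)(C)[C@H]1C([O-])=O | intermediate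
7 | (1S)-2,6,6-trimethylcyclohexa-2,4-diene-1-carboxylic acid ((S)-α-safranic acid) | CC1=CC=CC(C)(C)[C@H]1C(O)=O | intermediate
8 | (1S,4S,5S)-4-iodo-2,8,8-trimethyl-6-oxabicyclo[3.2.1]oct-2-en-7-one | CC1=C[C@H](I)[C@H]2OC(=O)[C@@H]1C2(C)C | intermediate
9 | (1S,5R)-2,8,8-trimethyl-6-oxabicyclo[3.2.1]oct-2-en-7-one | CC1=CC[C@H]2OC(=O)[C@@H]1C2(C)C | intermediate
10 | (1R,5S)-5-(hydroxymethyl)-4,6,6-trimethylcyclohex-3-en-1-ol | CC1=CC[C@@H](O)C(C)(C)[C@H]1CO | intermediate
11 | (1R,5S)-5-[(tert-butyldimethylsilyl)oxymethyl]-4,6,6-trimethylcyclohex-3-en-1-ol | CC1=CC[C@@H](O)C(C)(C)[C@H]1CO[Si](C)(C)C(C)(C)C | intermediate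
12 | isovaleryl chloride (3-methylbutanoyl chloride) | CC(C)CC(Cl)=O | starting material
13 | (1R,5S)-5-[(tert-butyldimethylsilyl)oxymethyl]-4,6,6-trimethylcyclohex-3-en-1-yl 3-methylbutanoate | CC1=CC[C@@H](OC(=O)CC(C)C)C(C)(C)[C@H]1CO[Si](C)(C)C(C)(C)C | intermediate
14 | (1R,5S)-5-(hydroxymethyl)-4,6,6-trimethylcyclohex-3-en-1-yl 3-methylbutanoate | CC1=CC[C@@H](OC(=O)CC(C)C)C(C)(C)[C@H]1CO | intermediate
15 | umbelliferone (7-hydroxy-2H-chromen-2-one) | Oc1ccc2ccc(=O)oc2c1 | starting material
16 | (1R,5S)-4,6,6-trimethyl-5-[(2-oxo-2H-chromen-7-yl)oxymethyl]cyclohex-3-en-1-yl 3-methylbutanoate | CC1=CC[C@@H](OC(=O)CC(C)C)C(C)(C)[C@H]1COc1ccc2ccc(=O)oc2c1 | target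

## Step count and least certain steps

Total step count: 11. Longest linear sequence: 11 steps (1 → 16); compounds 5, 12 and 15 are commercial and enter directly.

**Step 5 (key step).** The most likely failure is loss of site selectivity in the ring closure. The C1=C2 alkene is the more electron-rich one and C3 carries more positive charge than C4 in the iodonium ion, so closure onto C2 or C3, or four-membered closure onto C1, may compete. The allylic iodide may also solvolyse or eliminate during work-up. Fallback: from 7, the electrophile is changed to selenium. PhSeCl with K2CO3 in CH2Cl2 at −78 °C should give (1S,4S,5S)-2,8,8-trimethyl-4-(phenylselanyl)-6-oxabicyclo[3.2.1]oct-2-en-7-one F1 through a tighter, less cation-like bridged ion whose opening follows ring size rather than charge, and the product is not a labile halide. Bu3SnH with AIBN in toluene at 80 °C then cleaves the allylic C–Se bond through the same allyl radical, and the route is rejoined at 9.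

**Step 2.** The most likely failure is proton removal at the wrong site: the C1 methyl group lies next to the carboxylate and may be deprotonated faster than C4. If equilibration to 3 is incomplete, the exocyclic-methylene isomer of the acid would form on protonation. Return of the proton to C4 or C2 instead of C6 would give back conjugated material. Fallback: from 2, NBS with AIBN in PhCF3 at 80 °C (Wohl–Ziegler bromination, where hydrogen abstraction goes to the weakest C–H bond, the CH2 at C4) should give 5-bromo-2,6,6-trimethylcyclohexa-1,3-diene-1-carboxylic acid F2; its allylic isomers are equivalent for what follows. Zinc dust in AcOH–THF at 0 °C converts the C–Br bond into the zinc trienolate without any choice of proton, and protonation at C6 rejoins the route at 4.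

**Step 6.** The most likely failure is hydrogen transfer to the tertiary terminus C1 of the allyl radical, which would leave the alkene at C2=C3 and create an unwanted centre at C1. Decomposition of 8 before the chain starts is the second concern. Fallback: from 8, LiAlH4 in Et2O at −20 °C → rt replaces the radical by ionic hydride. Hydride should displace the allylic iodide at C3, either directly or after the C4 alkoxide freed by lactone reduction has closed a C3–C4 vinyl epoxide that hydride reopens at the allylic carbon. The lactone is reduced in the same flask, so the route is rejoined at 10 and one step is saved.

**Step 3.** The most likely failure is poor discrimination between the diastereomeric salts: co-crystallisation, oiling out, or too small a solubility difference, so that the acid is not brought to full enantiopurity. Fallback: from 4, preparative chromatography on a chiral stationary phase (amylose tris(3,5-dimethylphenylcarbamate), hexane–2-propanol with a little AcOH) separates the enantiomers of the free acid and delivers 7 directly, without 6.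

**Step 11.** The most likely failure is slow substitution at C7, a primary carbon with a fully substituted neighbour, so that the activated alcohol is consumed by side reactions of the azodicarboxylate before the phenoxide attacks. Fallback: from 14, Tf2O and 2,6-lutidine in CH2Cl2 at −78 °C should give the triflate (1R,5S)-4,6,6-trimethyl-5-[(trifluoromethanesulfonyl)oxymethyl]cyclohex-3-en-1-yl 3-methylbutanoate F3. Without purification it is treated with 15 and Cs2CO3 in MeCN at 0 °C → rt, where the much better leaving group allows displacement by the phenoxide at low temperature, and the route is rejoined at 16.

## Further compounds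

F1 | step 5 | (1S,4S,5S)-2,8,8-trimethyl-4-(phenylselanyl)-6-oxabicyclo[3.2.1]oct-2-en-7-one | CC1=C[C@H]([Se]c2ccccc2)[C@H]2OC(=O)[C@@H]1C2(C)C
F2 | step 2 | 5-bromo-2,6,6-trimethylcyclohexa-1,3-diene-1-carboxylic acid (racemic) | OC(=O)C1=C(C)C=CC(Br)C1(C)C
F0 | step 6 | none | none
F0 | step 3 | none | none
F3 | step 11 | (1R,5S)-4,6,6-trimethyl-5-[(trifluoromethanesulfonyl)oxymethyl]cyclohex-3-en-1-yl 3-methylbutanoate | CC1=CC[C@@H](OC(=O)CC(C)C)C(C)(C)[C@H]1COS(=O)(=O)C(F)(F)F
A1 | alternative 1 | (1R,5S)-5-(hydroxymethyl)-4,6,6-trimethylcyclohex-3-en-1-ol | CC1=CC[C@@H](O)C(C)(C)[C@H]1CO
A2 | alternative 1 | (2S,4R)-3,3-dimethyl-2-(prop-1-en-2-yl)hept-6-ene-1,4-diol | C=C(C)[C@H](CO)C(C)(C)[C@H](O)CC=C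
A3 | alternative 2 | chrysanthenone, 2,7,7-trimethylbicyclo[3.1.1]hept-2-en-6-one ((1S,5R) enantiomer drawn; would form as the racemate) | CC1=CC[C@H]2C(=O)[C@@H]1C2(C)C
A4 | alternative 2 | geranoyl chloride, (2E)-3,7-dimethylocta-2,6-dienoyl chloride | CC(C)=CCC/C(C)=C/C(Cl)=O
A5 | alternative 2 | (3Z)-3,7-dimethylocta-1,3,6-trien-1-one (vinylketene) | CC(C)=CC/C=C(C)\C=C=O
A6 | alternative 3 | (1R,5R)-2-hydroxy-2,8,8-trimethyl-6-oxabicyclo[3.2.1]octan-7-one (carbinol epimers) | CC1(O)CC[C@H]2OC(=O)[C@@H]1C2(C)C
A7 | alternative 3 | (5R)-3-bromo-4,4-dimethyl-5-(3-oxobutyl)oxolan-2-one | CC(=O)CC[C@H]1OC(=O)C(Br)C1(C)C
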